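**Retrosynthetic overview**

- Aikupikoxide D ⇒ an alpha-alkyl beta-ketophosphonate plus formaldehyde (Horner–Wadsworth–Emmons methylenation makes C10=CH2 last); C9–C10 comes from a C9 aldehyde and a lithiated C10–C14 phosphonate; the C1 methyl ester comes from a C1 silyl ether by oxidation after all strongly basic steps.
- Saturated 1,2-dioxane ⇒ 3,6-dihydro-1,2-dioxine carrying a C7≡C8 alkyne; diimide removes C4=C5 and C7≡C8 and leaves O1–O2 intact.
- Key disconnection C5–C6: the only ring (O1–O2–C3–C4–C5–C6) closes when a (Z)-vinylsilane (C4=C5–SiMe3) attacks an acyclic peroxycarbenium ion at C6, generated from a mixed methyl peroxyketal.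
- Peroxyketal ⇒ C3 hydroperoxide + dimethyl ketal of a propargylic ynone; C2 comes from an Evans syn-aldol, C3 is inverted by HOO− displacement of a mesylate, and C1 is kept as a silyl ether because an ester would not survive alkaline H2O2.
- Structural feature used: ring bond C5–C6 of the 1,2-dioxane joins the fully substituted peroxide carbon C6 to a carbon that can be vinylic (C4=C5), and C7–C8 can be a slim temporary alkyne that distinguishes the C6 chain from the C6 methyl.

Key step: step 10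

Remark on the chemistry: atom numbers are those of the natural product (C1 ester carbon; ring O1–O2–C3–C4–C5–C6 with O2 on C3 and O1 on C6; chain C7–C14), and the tert-butyldimethylsilyl ether of propargyl alcohol used in step 7 is assumed to be a purchasable material.

**Route**

Step 1
Reactants: 1 3-(trimethylsilyl)prop-2-ynal; 2 (S)-4-benzyl-3-propanoyl-1,3-oxazolidin-2-one
Product: 4 (S)-4-benzyl-3-[(2S,3S)-3-hydroxy-2-methyl-5-(trimethylsilyl)pent-4-ynoyl]-1,3-oxazolidin-2-one, via dibutylboron (Z)-enolate 3 (not isolated)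
Conditions: Bu2BOTf, i-Pr2NEt, CH2Cl2, 0 °C; then 1, −78 → 0 °C; pH 7 buffer, MeOH, 30% H2O2, 0 °C
Reagents that add atoms: none
Why: Evans syn-aldol reaction, in which the (Z)-boron enolate reacts through a chair Zimmerman–Traxler transition state on the face away from the benzyl group, which should set C2 (kept to the end) and a 2,3-syn C3 carbinol (inverted in step 6).

Step 2
Reactants: 4 (S)-4-benzyl-3-[(2S,3S)-3-hydroxy-2-methyl-5-(trimethylsilyl)pent-4-ynoyl]-1,3-oxazolidin-2-one
Product: 5 (2R,3S)-2-methyl-5-(trimethylsilyl)pent-4-yne-1,3-diol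
Conditions: LiBH4, H2O (1 equiv), Et2O, 0 °C
Reagents that add atoms: none
Why: Reductive cleavage of the N-acyloxazolidinone by borohydride gives the primary alcohol without touching C2 (its descriptor changes by priority only), and C1 is taken to the alcohol level because an ester would suffer perhydrolysis and beta-elimination in step 6.

Step 3
Reactants: 5 (2R,3S)-2-methyl-5-(trimethylsilyl)pent-4-yne-1,3-diol
Product: 6 (2R,3S)-1-[(tert-butyldiphenylsilyl)oxy]-2-methyl-5-(trimethylsilyl)pent-4-yn-3-ol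
Conditions: TBDPSCl, imidazole, CH2Cl2, 0 °C
Reagents that add atoms: tert-butyl(chloro)diphenylsilane, CC(C)(C)[Si](Cl)(c1ccccc1)c1ccccc1
Why: Silylation of a 1,3-diol with a bulky chlorosilane should take the less hindered primary hydroxyl and leave the C3 carbinol free.

Step 4
Reactants: 6 (2R,3S)-1-[(tert-butyldiphenylsilyl)oxy]-2-methyl-5-(trimethylsilyl)pent-4-yn-3-ol
Product: 7 (2R,3S,4Z)-1-[(tert-butyldiphenylsilyl)oxy]-2-methyl-5-(trimethylsilyl)pent-4-en-3-ol
Conditions: H2 (1 atm), nickel boride from Ni(OAc)2·4H2O and NaBH4, ethylenediamine, EtOH, rt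
Reagents that add atoms: none
Why: Semihydrogenation of the silylalkyne on amine-poisoned nickel boride delivers both hydrogens to one face (syn addition) and should stop at the (Z)-vinylsilane that the cyclisation needs.

Step 5
Reactants: 7 (2R,3S,4Z)-1-[(tert-butyldiphenylsilyl)oxy]-2-methyl-5-(trimethylsilyl)pent-4-en-3-ol
Product: 8 (2R,3S,4Z)-1-[(tert-butyldiphenylsilyl)oxy]-2-methyl-5-(trimethylsilyl)pent-4-en-3-yl methanesulfonate
Conditions: MsCl, Et3N, CH2Cl2, −20 °C; used crude at once
Reagents that add atoms: methanesulfonyl chloride, CS(=O)(=O)Cl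
Why: Sulfonylation of the secondary allylic alcohol forms only an O–S bond, so C3 keeps its configuration and gains a leaving group.

Step 6
Reactants: 8 (2R,3S,4Z)-1-[(tert-butyldiphenylsilyl)oxy]-2-methyl-5-(trimethylsilyl)pent-4-en-3-yl methanesulfonate
Product: 9 tert-butyl{[(2R,3R,4Z)-3-hydroperoxy-2-methyl-5-(trimethylsilyl)pent-4-en-1-yl]oxy}diphenylsilane
Conditions: 50% aq. H2O2, KOH, MeOH/THF, 0 °C
Reagents that add atoms: hydrogen peroxide, OO
Why: SN2 displacement of the secondary mesylate by the hydroperoxide anion (alpha-effect nucleophile, weak base) should invert C3 to the 2,3-anti hydroperoxide, with the trimethylsilyl group on C5 blocking the SN2′ terminus and no carbonyl present to promote elimination.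

Step 7
Reactants: 10 tert-butyldimethyl(prop-2-yn-1-yloxy)silane; 11 N-methoxy-N-methylacetamide
Product: 13 5-[(tert-butyldimethylsilyl)oxy]pent-3-yn-2-one, via lithium acetylide 12 (not isolated)
Conditions: n-BuLi, THF, −78 °C; then 11, −78 → 0 °C; aq. NH4Cl
Reagents that add atoms: none
Why: Acylation of the lithium acetylide by the N-methoxy-N-methylamide passes through a stable chelated tetrahedral intermediate, so the ynone should form without over-addition.

Step 8
Reactants: 13 5-[(tert-butyldimethylsilyl)oxy]pent-3-yn-2-one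
Product: 14 tert-butyl[(4,4-dimethoxypent-2-yn-1-yl)oxy]dimethylsilane
Conditions: MeOSiMe3, TMSOTf (cat.), CH2Cl2, −78 → −30 °C; pyridine quench
Reagents that add atoms: methoxytrimethylsilane, CO[Si](C)(C)C
Why: Noyori ketalisation (silyl triflate-catalysed exchange with the methyl silyl ether) should give the dimethyl ketal under aprotic conditions that spare the silyl ether and avoid conjugate addition of methanol to the ynone.

Step 9
Reactants: 9 tert-butyl{[(2R,3R,4Z)-3-hydroperoxy-2-methyl-5-(trimethylsilyl)pent-4-en-1-yl]oxy}diphenylsilane; 14 tert-butyl[(4,4-dimethoxypent-2-yn-1-yl)oxy]dimethylsilane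
Product: 15 tert-butyl{[(2R,3R,4Z)-3-({5-[(tert-butyldimethylsilyl)oxy]-2-methoxypent-3-yn-2-yl}peroxy)-2-methyl-5-(trimethylsilyl)pent-4-en-1-yl]oxy}diphenylsilane (both epimers at the peroxyketal carbon C6)
Conditions: 14 (excess), camphorsulfonic acid (cat.), 4 Å molecular sieves, CH2Cl2, 0 °C → rt; Et3N quench
Reagents that add atoms: none
Why: Acid-catalysed transketalisation, in which the ketal ionises to an alkynyl oxocarbenium ion that the hydroperoxide captures at carbon, should be driven to the mixed peroxyketal by excess ketal and uptake of methanol by the sieves; the two C6 epimers converge in step 10.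

Step 10
Reactants: 15 mixed methyl peroxyketal (both C6 epimers)
Product: 18 tert-butyl{[(2R)-2-{(3S,6R)-6-[3-(tert-butyldimethylsilyloxy)prop-1-yn-1-yl]-6-methyl-3,6-dihydro-1,2-dioxin-3-yl}propyl]oxy}diphenylsilane, via peroxycarbenium ion 16 (not isolated), via ring-closed beta-silyl cation 17 (not isolated)
Conditions: SnCl4 (1.1 equiv), CH2Cl2, −78 °C; Et3N/MeOH then aq. NaHCO3 at −78 °C
Reagents that add atoms: none
Why: Proposed new method: SnCl4 should bind the methoxy oxygen of 15 and ionise it to the alkyne-conjugated peroxycarbenium ion 16, the silicon-bearing carbon C5 of the (Z)-vinylsilane then attacks C6 to give the beta-silyl cation 17 (charge at C4), and chloride removes the trimethylsilyl group to leave the cis C4=C5 alkene of 18. The closest known reactions are the trapping of peroxycarbenium ions from monoperoxyketals by allylsilanes and tethered alkenes and the vinylsilane-terminated oxocarbenium cyclisation to 5,6-dihydro-2H-pyrans, with O2 here taking the place of the ring CH2 next to oxygen. The single ring O1–O2–C3–C4–C5–C6 closes in a 6-endo mode with respect to both the vinylsilane and the C6=O1 cation through a chair-like transition state. The new stereocentre C6 is controlled by C3: the branched C3 substituent sits pseudo-equatorial, the C6 methyl (anti to O2 in the cation) pseudo-equatorial and the slim alkynyl group pseudo-axial, which places the alkynyl chain cis to the C3 side chain as the target requires. The step needs ionisation of C–OMe and not C–OO (secured by the more basic ether oxygen and low temperature), attack through C5 and not C4 (secured by silicon, which stabilises only the C4 cation and would leave an unstabilised alpha-silyl cation in the five-ring alternative) and attack at C6 and not at the remote alkyne carbon C8 (secured by the tether length). C1 is kept as a bulky tert-butyldiphenylsilyl ether so that no carbonyl or hydroxyl can chelate tin or trap the cation, and the quench is done cold because the tertiary allylic and propargylic C6–O1 bond of 18 can ionise again.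

Step 11
Reactants: 18 3,6-dihydro-1,2-dioxine with the C7≡C8 alkyne
Product: 19 tert-butyl{[(2R)-2-{(3S,6S)-6-[3-(tert-butyldimethylsilyloxy)propyl]-6-methyl-1,2-dioxan-3-yl}propyl]oxy}diphenylsilane
Conditions: KO2CN=NCO2K (large excess, in portions), AcOH, MeOH/CH2Cl2, 0 °C → rt
Reagents that add atoms: none
Why: Diimide reduction transfers H2 to C=C and C≡C through a concerted cyclic transition state and does not reduce O–O, so excess reagent should saturate C4=C5 and C7≡C8 without touching a stereocentre (the C6 descriptor changes by priority only).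

Step 12
Reactants: 19 bis-silyl 1,2-dioxane
Product: 20 (3S,6S)-3-{(2R)-1-[(tert-butyldiphenylsilyl)oxy]propan-2-yl}-6-(3-hydroxypropyl)-6-methyl-1,2-dioxane
Conditions: PPTS, MeOH, rt
Reagents that add atoms: none
Why: Acid-catalysed methanolysis of silyl ethers removes the primary tert-butyldimethylsilyl group much faster than the tert-butyldiphenylsilyl group, and the saturated dialkyl peroxide tolerates the mild acid.

Step 13
Reactants: 20 C9 alcohol
Product: 21 (3S,6R)-3-{(2R)-1-[(tert-butyldiphenylsilyl)oxy]propan-2-yl}-6-methyl-6-(3-oxopropyl)-1,2-dioxane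
Conditions: Dess–Martin periodinane, NaHCO3, CH2Cl2, 0 °C → rt
Reagents that add atoms: none
Why: Dess–Martin oxidation converts the primary alcohol to the C9 aldehyde under neutral buffered conditions that leave the peroxide alone, and the aldehyde is gamma to O1 so no elimination path exists.

Step 14
Reactants: 22 ethyl 5-bromopentanoate
Product: 23 ethyl 5-(diethoxyphosphoryl)pentanoate
Conditions: P(OEt)3, neat, 150 °C, EtBr distilled off
Reagents that add atoms: triethyl phosphite, CCOP(OCC)OCC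
Why: Michaelis–Arbuzov reaction of a primary bromide with triethyl phosphite gives the phosphonate that will become C10.

Step 15
Reactants: 23 ethyl 5-(diethoxyphosphoryl)pentanoate
Product: 24 diethyl (5-hydroxy-5-methylhexyl)phosphonate
Conditions: MeMgBr (2.5 equiv), THF, −20 → 0 °C; aq. NH4Cl
Reagents that add atoms: methylmagnesium bromide, C[Mg]Br
Why: Double Grignard addition to the carboxylic ester builds the C14 tertiary alcohol, the ester being far more electrophilic than the phosphonate at low temperature.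

Step 16
Reactants: 24 diethyl (5-hydroxy-5-methylhexyl)phosphonate
Product: 25 diethyl {5-methyl-5-[(triethylsilyl)oxy]hexyl}phosphonate
Conditions: TESOTf, 2,6-lutidine, CH2Cl2, 0 °C
Reagents that add atoms: triethylsilyl trifluoromethanesulfonate, CC[Si](CC)(CC)OS(=O)(=O)C(F)(F)F
Why: Silylation of the hindered tertiary alcohol with a silyl triflate removes the acidic proton before the phosphonate is lithiated.

Step 17
Reactants: 25 diethyl {5-methyl-5-[(triethylsilyl)oxy]hexyl}phosphonate; 21 C9 aldehyde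
Product: 27 (3S,6S)-3-{(2R)-1-[(tert-butyldiphenylsilyl)oxy]propan-2-yl}-6-{4-(diethoxyphosphoryl)-3-hydroxy-8-methyl-8-[(triethylsilyl)oxy]nonyl}-6-methyl-1,2-dioxane (C9/C10 diastereomer mixture), via alpha-lithiated phosphonate 26 (not isolated)
Conditions: n-BuLi, THF, −78 °C; then 21, −78 °C; aq. NH4Cl at −78 °C
Reagents that add atoms: none
Why: Carbonyl addition of the alpha-lithiated alkylphosphonate to the aldehyde at −78 °C forms C9–C10 while the molecule still carries no ester, and the two new stereocentres need no control because both become sp2.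

Step 18
Reactants: 27 beta-hydroxyphosphonate
Product: 28 (3S,6R)-3-{(2R)-1-[(tert-butyldiphenylsilyl)oxy]propan-2-yl}-6-{4-(diethoxyphosphoryl)-8-methyl-3-oxo-8-[(triethylsilyl)oxy]nonyl}-6-methyl-1,2-dioxane (C10 epimers)
Conditions: Dess–Martin periodinane, NaHCO3, CH2Cl2, rt
Reagents that add atoms: none
Why: Dess–Martin oxidation of the secondary alcohol gives the beta-ketophosphonate and removes the uncontrolled C9 centre.

Step 19
Reactants: 28 beta-ketophosphonate
Product: 29 (2R)-2-{(3S,6R)-6-[4-(diethoxyphosphoryl)-8-hydroxy-8-methyl-3-oxononyl]-6-methyl-1,2-dioxan-3-yl}propan-1-ol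
Conditions: HF·pyridine, pyridine, THF, 0 °C → rt
Reagents that add atoms: none
Why: Fluoride-driven desilylation (strong Si–F bond) under buffered non-basic conditions should remove both the tert-butyldiphenylsilyl and the triethylsilyl ether in one operation.

Step 20
Reactants: 29 C1 primary alcohol
Product: 31 (2S)-2-{(3S,6R)-6-[4-(diethoxyphosphoryl)-8-hydroxy-8-methyl-3-oxononyl]-6-methyl-1,2-dioxan-3-yl}propanoic acid, via C1 aldehyde 30 (not isolated)
Conditions: TEMPO (cat.), PhI(OAc)2, MeCN/H2O, rt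
Reagents that add atoms: water, O
Why: Oxoammonium (TEMPO) oxidation with PhI(OAc)2 as terminal oxidant takes the primary alcohol through aldehyde 30 and its hydrate to the acid, the tertiary alcohol is inert, and the weakly acidic medium should avoid beta-elimination of the peroxide and epimerisation at C2.

Step 21
Reactants: 31 C1 carboxylic acid
Product: 32 methyl (2S)-2-{(3S,6R)-6-[4-(diethoxyphosphoryl)-8-hydroxy-8-methyl-3-oxononyl]-6-methyl-1,2-dioxan-3-yl}propanoate
Conditions: TMSCHN2, MeOH/toluene, 0 °C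
Reagents that add atoms: (trimethylsilyl)diazomethane, C[Si](C)(C)C=[N+]=[N-]
Why: Diazoalkane esterification methylates the carboxylic acid under neutral conditions and is selective for the acid over the much less acidic beta-ketophosphonate C–H.

Step 22
Reactants: 32 beta-ketophosphonate methyl ester
Product: 33 aikupikoxide D, methyl (2S)-2-[(3S,6R)-6-(8-hydroxy-8-methyl-4-methylidene-3-oxononyl)-6-methyl-1,2-dioxan-3-yl]propanoate
Conditions: 37% aq. CH2O, K2CO3, THF/H2O, 0 °C → rt
Reagents that add atoms: formaldehyde, C=O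
Why: Horner–Wadsworth–Emmons olefination of the alpha-substituted beta-ketophosphonate with formaldehyde under mild carbonate conditions should give the 1,1-disubstituted enone directly and removes the unassigned C10 centre, with the enone made last so that it meets no oxidant, diazo reagent or strong nucleophile.

**Compound list**

1 | 3-(trimethylsilyl)prop-2-ynal | C[Si](C)(C)C#CC=O | starting material
2 | (S)-4-benzyl-3-propanoyl-1,3-oxazolidin-2-one | CCC(=O)N1[C@@H](Cc2ccccc2)COC1=O | starting material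
3 | dibutylboron (Z)-enolate of 2 | C/C=C(\OB(CCCC)CCCC)N1[C@@H](Cc2ccccc2)COC1=O | intermediate (not isolated)
4 | (S)-4-benzyl-3-[(2S,3S)-3-hydroxy-2-methyl-5-(trimethylsilyl)pent-4-ynoyl]-1,3-oxazolidin-2-one | O=C1OC[C@H](Cc2ccccc2)N1C(=O)[C@@H](C)[C@H](O)C#C[Si](C)(C)C | intermediate
5 | (2R,3S)-2-methyl-5-(trimethylsilyl)pent-4-yne-1,3-diol | OC[C@@H](C)[C@H](O)C#C[Si](C)(C)C | intermediate
6 | (2R,3S)-1-[(tert-butyldiphenylsilyl)oxy]-2-methyl-5-(trimethylsilyl)pent-4-yn-3-ol | CC(C)(C)[Si](c1ccccc1)(c1ccccc1)OC[C@@H](C)[C@H](O)C#C[Si](C)(C)C | intermediate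
7 | (2R,3S,4Z)-1-[(tert-butyldiphenylsilyl)oxy]-2-methyl-5-(trimethylsilyl)pent-4-en-3-ol | CC(C)(C)[Si](c1ccccc1)(c1ccccc1)OC[C@@H](C)[C@H](O)/C=C\[Si](C)(C)C | intermediate
8 | (2R,3S,4Z)-1-[(tert-butyldiphenylsilyl)oxy]-2-methyl-5-(trimethylsilyl)pent-4-en-3-yl methanesulfonate | CC(C)(C)[Si](c1ccccc1)(c1ccccc1)OC[C@@H](C)[C@H](OS(C)(=O)=O)/C=C\[Si](C)(C)C | intermediate
9 | tert-butyl{[(2R,3R,4Z)-3-hydroperoxy-2-methyl-5-(trimethylsilyl)pent-4-en-1-yl]oxy}diphenylsilane | CC(C)(C)[Si](c1ccccc1)(c1ccccc1)OC[C@@H](C)[C@@H](OO)/C=C\[Si](C)(C)C | intermediate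
10 | tert-butyldimethyl(prop-2-yn-1-yloxy)silane | C#CCO[Si](C)(C)C(C)(C)C | starting material
11 | N-methoxy-N-methylacetamide | CC(=O)N(C)OC | starting material
12 | lithium acetylide of 10 | [Li]C#CCO[Si](C)(C)C(C)(C)C | intermediate (not isolated)
13 | 5-[(tert-butyldimethylsilyl)oxy]pent-3-yn-2-one | CC(=O)C#CCO[Si](C)(C)C(C)(C)C | intermediate
14 | tert-butyl[(4,4-dimethoxypent-2-yn-1-yl)oxy]dimethylsilane | COC(C)(OC)C#CCO[Si](C)(C)C(C)(C)C | intermediate
15 | mixed methyl peroxyketal of 9 with the ynone, tert-butyl{[(2R,3R,4Z)-3-({5-[(tert-butyldimethylsilyl)oxy]-2-methoxypent-3-yn-2-yl}peroxy)-2-methyl-5-(trimethylsilyl)pent-4-en-1-yl]oxy}diphenylsilane, both C6 epimers | COC(C)(C#CCO[Si](C)(C)C(C)(C)C)OO[C@@H](/C=C\[Si](C)(C)C)[C@H](C)CO[Si](c1ccccc1)(c1ccccc1)C(C)(C)C | intermediate (key-step precursor)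
16 | peroxycarbenium ion from 15 by loss of methoxide (C6=O1+) | CC(C#CCO[Si](C)(C)C(C)(C)C)=[O+]O[C@@H](/C=C\[Si](C)(C)C)[C@H](C)CO[Si](c1ccccc1)(c1ccccc1)C(C)(C)C | intermediate (not isolated)
17 | ring-closed beta-silyl cation (C5–C6 formed, SiMe3 on C5, charge at C4) | CC(C)(C)[Si](C)(C)OCC#C[C@@]1(C)C([Si](C)(C)C)[CH+][C@@H]([C@H](C)CO[Si](c2ccccc2)(c2ccccc2)C(C)(C)C)OO1 | intermediate (not isolated)
18 | tert-butyl{[(2R)-2-{(3S,6R)-6-[3-(tert-butyldimethylsilyloxy)prop-1-yn-1-yl]-6-methyl-3,6-dihydro-1,2-dioxin-3-yl}propyl]oxy}diphenylsilane | CC(C)(C)[Si](C)(C)OCC#C[C@@]1(C)C=C[C@@H]([C@H](C)CO[Si](c2ccccc2)(c2ccccc2)C(C)(C)C)OO1 | intermediate (key-step product)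
19 | tert-butyl{[(2R)-2-{(3S,6S)-6-[3-(tert-butyldimethylsilyloxy)propyl]-6-methyl-1,2-dioxan-3-yl}propyl]oxy}diphenylsilane | CC(C)(C)[Si](C)(C)OCCC[C@@]1(C)CC[C@@H]([C@H](C)CO[Si](c2ccccc2)(c2ccccc2)C(C)(C)C)OO1 | intermediate
20 | (3S,6S)-3-{(2R)-1-[(tert-butyldiphenylsilyl)oxy]propan-2-yl}-6-(3-hydroxypropyl)-6-methyl-1,2-dioxane | OCCC[C@@]1(C)CC[C@@H]([C@H](C)CO[Si](c2ccccc2)(c2ccccc2)C(C)(C)C)OO1 | intermediate
21 | (3S,6R)-3-{(2R)-1-[(tert-butyldiphenylsilyl)oxy]propan-2-yl}-6-methyl-6-(3-oxopropyl)-1,2-dioxane | O=CCC[C@@]1(C)CC[C@@H]([C@H](C)CO[Si](c2ccccc2)(c2ccccc2)C(C)(C)C)OO1 | intermediate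
22 | ethyl 5-bromopentanoate | CCOC(=O)CCCCBr | starting material
23 | ethyl 5-(diethoxyphosphoryl)pentanoate | CCOC(=O)CCCCP(=O)(OCC)OCC | intermediate
24 | diethyl (5-hydroxy-5-methylhexyl)phosphonate | CCOP(=O)(CCCCC(C)(C)O)OCC | intermediate
25 | diethyl {5-methyl-5-[(triethylsilyl)oxy]hexyl}phosphonate | CCOP(=O)(CCCCC(C)(C)O[Si](CC)(CC)CC)OCC | intermediate
26 | alpha-lithiated phosphonate from 25 | [Li]C(CCCC(C)(C)O[Si](CC)(CC)CC)P(=O)(OCC)OCC | intermediate (not isolated)
27 | (3S,6S)-3-{(2R)-1-[(tert-butyldiphenylsilyl)oxy]propan-2-yl}-6-{4-(diethoxyphosphoryl)-3-hydroxy-8-methyl-8-[(triethylsilyl)oxy]nonyl}-6-methyl-1,2-dioxane, C9/C10 diastereomer mixture | CCOP(=O)(OCC)C(CCCC(C)(C)O[Si](CC)(CC)CC)C(O)CC[C@@]1(C)CC[C@@H]([C@H](C)CO[Si](c2ccccc2)(c2ccccc2)C(C)(C)C)OO1 | intermediate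
28 | (3S,6R)-3-{(2R)-1-[(tert-butyldiphenylsilyl)oxy]propan-2-yl}-6-{4-(diethoxyphosphoryl)-8-methyl-3-oxo-8-[(triethylsilyl)oxy]nonyl}-6-methyl-1,2-dioxane, C10 epimers | CCOP(=O)(OCC)C(CCCC(C)(C)O[Si](CC)(CC)CC)C(=O)CC[C@@]1(C)CC[C@@H]([C@H](C)CO[Si](c2ccccc2)(c2ccccc2)C(C)(C)C)OO1 | intermediate
29 | (2R)-2-{(3S,6R)-6-[4-(diethoxyphosphoryl)-8-hydroxy-8-methyl-3-oxononyl]-6-methyl-1,2-dioxan-3-yl}propan-1-ol | CCOP(=O)(OCC)C(CCCC(C)(C)O)C(=O)CC[C@@]1(C)CC[C@@H]([C@H](C)CO)OO1 | intermediate
30 | (2S)-2-{(3S,6R)-6-[4-(diethoxyphosphoryl)-8-hydroxy-8-methyl-3-oxononyl]-6-methyl-1,2-dioxan-3-yl}propanal | CCOP(=O)(OCC)C(CCCC(C)(C)O)C(=O)CC[C@@]1(C)CC[C@@H]([C@H](C)C=O)OO1 | intermediate (not isolated)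
31 | (2S)-2-{(3S,6R)-6-[4-(diethoxyphosphoryl)-8-hydroxy-8-methyl-3-oxononyl]-6-methyl-1,2-dioxan-3-yl}propanoic acid | CCOP(=O)(OCC)C(CCCC(C)(C)O)C(=O)CC[C@@]1(C)CC[C@@H]([C@H](C)C(=O)O)OO1 | intermediate
32 | methyl (2S)-2-{(3S,6R)-6-[4-(diethoxyphosphoryl)-8-hydroxy-8-methyl-3-oxononyl]-6-methyl-1,2-dioxan-3-yl}propanoate | CCOP(=O)(OCC)C(CCCC(C)(C)O)C(=O)CC[C@@]1(C)CC[C@@H]([C@H](C)C(=O)OC)OO1 | intermediate
33 | aikupikoxide D, methyl (2S)-2-[(3S,6R)-6-(8-hydroxy-8-methyl-4-methylidene-3-oxononyl)-6-methyl-1,2-dioxan-3-yl]propanoate | C=C(CCCC(C)(C)O)C(=O)CC[C@@]1(C)CC[C@@H]([C@H](C)C(=O)OC)OO1 | target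

**Step count**

Total: 22 steps. Longest linear sequence: 17 steps (steps 1–6, 9–13 and 17–22).

**Steps most likely to fail**

Step 10 (peroxycarbenium/vinylsilane ring closure). The vinylsilane is deactivated by the allylic peroxide oxygen, so the cation may fragment by O–O heterolysis (Criegee/Hock-type) or be taken by chloride before the ring closes. Face selection at C6 may also be low, and the product may re-ionise at its doubly activated C6–O1 bond.

Fallback, known chemistry, setting out from 2 and returning at 19: C6–O1 is made by cobalt-catalysed hydroperoxysilylation of a 1,1-disubstituted alkene and the ring by intramolecular alkylation of the hydroperoxide. Diethyl 4-oxoheptanedioate is methylenated (Ph3P=CH2, THF) to diethyl 4-methylideneheptanedioate F1 and reduced (LiAlH4) to 4-methylideneheptane-1,7-diol F2. Monosilylation (NaH, TBSCl) gives 7-[(tert-butyldimethylsilyl)oxy]-4-methylideneheptan-1-ol F3, and Dess–Martin oxidation gives 7-[(tert-butyldimethylsilyl)oxy]-4-methylideneheptanal F4. Evans syn-aldol reaction of 2 with F4 (Bu2BOTf, i-Pr2NEt) should give (S)-4-benzyl-3-[(2S,3R)-9-(tert-butyldimethylsilyloxy)-3-hydroxy-2-methyl-6-methylidenenonanoyl]-1,3-oxazolidin-2-one F5. LiBH4 gives (2R,3R)-9-[(tert-butyldimethylsilyl)oxy]-2-methyl-6-methylidenenonane-1,3-diol F6, TBDPSCl/imidazole the primary silyl ether (2R,3R)-9-[(tert-butyldimethylsilyl)oxy]-1-[(tert-butyldiphenylsilyl)oxy]-2-methyl-6-methylidenenonan-3-ol F7, and MsCl/Et3N its C3 methanesulfonate F8. Mukaiyama–Isayama hydroperoxysilylation (Co(acac)2 cat., O2, Et3SiH) places the peroxide on the tertiary carbon C6 to give the triethylsilyl peroxide mesylate F9 as both C6 epimers. Methanolysis (K2CO3, MeOH) frees the tertiary hydroperoxide mesylate F10, and KOt-Bu/18-crown-6 in THF closes the 1,2-dioxane by 6-exo displacement of the C3 mesylate with inversion. This gives 19 together with its C6 epimer, to be separated by chromatography, since C6 is not controlled on this path.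

Step 6 (hydroperoxide displacement). E2 elimination toward the conjugated diene, SN2′ attack, or base-induced decomposition of the allylic hydroperoxide may outrun substitution at the hindered secondary centre.

Fallback, setting out from 5 and returning at 9: the C3–OO bond is made by acid-activated opening of an oxetane instead of base-mediated sulfonate displacement. Semihydrogenation of 5 (H2, nickel boride from Ni(OAc)2·4H2O and NaBH4, ethylenediamine) gives (2R,3S,4Z)-2-methyl-5-(trimethylsilyl)pent-4-ene-1,3-diol F11. TsCl/pyridine at the primary hydroxyl gives (2R,3S,4Z)-3-hydroxy-2-methyl-5-(trimethylsilyl)pent-4-en-1-yl 4-methylbenzenesulfonate F12, and KOt-Bu in THF closes (2S,3R)-3-methyl-2-[(Z)-2-(trimethylsilyl)ethenyl]oxetane F13 without touching C3. Ethereal H2O2 with catalytic TMSOTf at −78 °C should open the activated oxetane at the allylic carbon C3 with inversion to (2R,3R,4Z)-3-hydroperoxy-2-methyl-5-(trimethylsilyl)pent-4-en-1-ol F14. Both oxygens are silylated (TBDPSCl, imidazole, DMF) to the bis-silyl compound tert-butyl{[(2R,3R,4Z)-3-[(tert-butyldiphenylsilyl)peroxy]-2-methyl-5-(trimethylsilyl)pent-4-en-1-yl]oxy}diphenylsilane F15, and selective cleavage of the labile silyl peroxide (K2CO3, MeOH, 0 °C) returns 9.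

Step 11 (exhaustive diimide reduction). Reduction may stall at the C7=C8 cis-alkene beside the quaternary C6, and long exposure to acetic acid and reagent may erode the allylic/propargylic peroxide.

Fallback, setting out from 9 and returning at 19: the alkyne is dispensed with, so that only the ring alkene needs diimide. 5-Hydroxypentan-2-one is silylated (TBSCl, imidazole) to 5-[(tert-butyldimethylsilyl)oxy]pentan-2-one F16 and ketalised as in step 8 to tert-butyl[(4,4-dimethoxypentyl)oxy]dimethylsilane F17. Exchange with 9 as in step 9 gives the saturated mixed peroxyketal tert-butyl{[(2R,3R,4Z)-3-({5-[(tert-butyldimethylsilyl)oxy]-2-methoxypentan-2-yl}peroxy)-2-methyl-5-(trimethylsilyl)pent-4-en-1-yl]oxy}diphenylsilane F18. SnCl4 cyclisation as in step 10 gives tert-butyl{[(2R)-2-{(3S,6S)-6-[3-(tert-butyldimethylsilyloxy)propyl]-6-methyl-3,6-dihydro-1,2-dioxin-3-yl}propyl]oxy}diphenylsilane F19, and one diimide reduction of the ring alkene gives 19. Without the alkyne the two C6 substituents are of similar size, so C6 selectivity is given up and the epimers are separated.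

**Further compounds**

F1 | step 10 | diethyl 4-methylideneheptanedioate | C=C(CCC(=O)OCC)CCC(=O)OCC
F2 | step 10 | 4-methylideneheptane-1,7-diol | C=C(CCCO)CCCO
F3 | step 10 | 7-[(tert-butyldimethylsilyl)oxy]-4-methylideneheptan-1-ol | C=C(CCCO)CCCO[Si](C)(C)C(C)(C)C
F4 | step 10 | 7-[(tert-butyldimethylsilyl)oxy]-4-methylideneheptanal | C=C(CCC=O)CCCO[Si](C)(C)C(C)(C)C
F5 | step 10 | (S)-4-benzyl-3-[(2S,3R)-9-(tert-butyldimethylsilyloxy)-3-hydroxy-2-methyl-6-methylidenenonanoyl]-1,3-oxazolidin-2-one | O=C1OC[C@H](Cc2ccccc2)N1C(=O)[C@@H](C)[C@H](O)CCC(=C)CCCO[Si](C)(C)C(C)(C)C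
F6 | step 10 | (2R,3R)-9-[(tert-butyldimethylsilyl)oxy]-2-methyl-6-methylidenenonane-1,3-diol | OC[C@@H](C)[C@H](O)CCC(=C)CCCO[Si](C)(C)C(C)(C)C
F7 | step 10 | (2R,3R)-9-[(tert-butyldimethylsilyl)oxy]-1-[(tert-butyldiphenylsilyl)oxy]-2-methyl-6-methylidenenonan-3-ol | CC(C)(C)[Si](c1ccccc1)(c1ccccc1)OC[C@@H](C)[C@H](O)CCC(=C)CCCO[Si](C)(C)C(C)(C)C
F8 | step 10 | (2R,3R)-9-[(tert-butyldimethylsilyl)oxy]-1-[(tert-butyldiphenylsilyl)oxy]-2-methyl-6-methylidenenonan-3-yl methanesulfonate | CC(C)(C)[Si](c1ccccc1)(c1ccccc1)OC[C@@H](C)[C@H](OS(C)(=O)=O)CCC(=C)CCCO[Si](C)(C)C(C)(C)C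
F9 | step 10 | (2R,3R)-9-[(tert-butyldimethylsilyl)oxy]-1-[(tert-butyldiphenylsilyl)oxy]-2,6-dimethyl-6-[(triethylsilyl)peroxy]nonan-3-yl methanesulfonate, both C6 epimers | CC(C)(C)[Si](c1ccccc1)(c1ccccc1)OC[C@@H](C)[C@H](OS(C)(=O)=O)CCC(C)(OO[Si](CC)(CC)CC)CCCO[Si](C)(C)C(C)(C)C
F10 | step 10 | (2R,3R)-9-[(tert-butyldimethylsilyl)oxy]-1-[(tert-butyldiphenylsilyl)oxy]-6-hydroperoxy-2,6-dimethylnonan-3-yl methanesulfonate, both C6 epimers | CC(C)(C)[Si](c1ccccc1)(c1ccccc1)OC[C@@H](C)[C@H](OS(C)(=O)=O)CCC(C)(OO)CCCO[Si](C)(C)C(C)(C)C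
F11 | step 6 | (2R,3S,4Z)-2-methyl-5-(trimethylsilyl)pent-4-ene-1,3-diol | OC[C@@H](C)[C@H](O)/C=C\[Si](C)(C)C
F12 | step 6 | (2R,3S,4Z)-3-hydroxy-2-methyl-5-(trimethylsilyl)pent-4-en-1-yl 4-methylbenzenesulfonate | Cc1ccc(cc1)S(=O)(=O)OC[C@@H](C)[C@H](O)/C=C\[Si](C)(C)C
F13 | step 6 | (2S,3R)-3-methyl-2-[(Z)-2-(trimethylsilyl)ethenyl]oxetane | C[C@@H]1CO[C@@H]1/C=C\[Si](C)(C)C
F14 | step 6 | (2R,3R,4Z)-3-hydroperoxy-2-methyl-5-(trimethylsilyl)pent-4-en-1-ol | OC[C@@H](C)[C@@H](OO)/C=C\[Si](C)(C)C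
F15 | step 6 | tert-butyl{[(2R,3R,4Z)-3-[(tert-butyldiphenylsilyl)peroxy]-2-methyl-5-(trimethylsilyl)pent-4-en-1-yl]oxy}diphenylsilane | CC(C)(C)[Si](c1ccccc1)(c1ccccc1)OC[C@@H](C)[C@@H](OO[Si](c1ccccc1)(c1ccccc1)C(C)(C)C)/C=C\[Si](C)(C)C
F16 | step 11 | 5-[(tert-butyldimethylsilyl)oxy]pentan-2-one | CC(=O)CCCO[Si](C)(C)C(C)(C)C
F17 | step 11 | tert-butyl[(4,4-dimethoxypentyl)oxy]dimethylsilane | COC(C)(OC)CCCO[Si](C)(C)C(C)(C)C
F18 | step 11 | tert-butyl{[(2R,3R,4Z)-3-({5-[(tert-butyldimethylsilyl)oxy]-2-methoxypentan-2-yl}peroxy)-2-methyl-5-(trimethylsilyl)pent-4-en-1-yl]oxy}diphenylsilane, both C6 epimers | COC(C)(CCCO[Si](C)(C)C(C)(C)C)OO[C@@H](/C=C\[Si](C)(C)C)[C@H](C)CO[Si](c1ccccc1)(c1ccccc1)C(C)(C)C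
F19 | step 11 | tert-butyl{[(2R)-2-{(3S,6S)-6-[3-(tert-butyldimethylsilyloxy)propyl]-6-methyl-3,6-dihydro-1,2-dioxin-3-yl}propyl]oxy}diphenylsilane | CC(C)(C)[Si](C)(C)OCCC[C@@]1(C)C=C[C@@H]([C@H](C)CO[Si](c2ccccc2)(c2ccccc2)C(C)(C)C)OO1
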